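## Retrosynthetic overview
1. Ludongnin I (19) ← exo-face hydrogenation of the C16=C17 enone, which comes from a Saegusa oxidation of the 16-methyl ketone. The bicyclo[3.2.1]octanone is made by a 5-exo α-keto radical cyclization (C16→C13) onto a cyclohexene.
2. The cyclohexene ring C and the C8 quaternary centre come from a Diels–Alder reaction of butadiene with a spiro 3-propionyl-5,6-dihydropyran-2-one (C8=C9). That enone comes from an intramolecular Knoevenagel condensation of a C9 aldehyde with a C20 β-ketoester.
3. The C10 quaternary centre comes from ester-enolate hydroxymethylation anti to the cis-fused 6,19-lactone. That lactone/ring A comes from a Diels–Alder reaction of 4-methylbutenolide (1) with methyl 2,4-pentadienoate (2), the proposed new enantioselective step.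
4. The lactone is converted to the C6 methyl acetal early so that it survives the later steps.
5. Ring order: ring A + 6,19-THF lactone (Step 1) → spiro δ-lactone (Step 9) → ring C (Step 10) → ring D (Step 12) → C16 methyl (Step 15).

Assumptions (ent-kaurane numbering throughout):
- The 6-OMe of the target is the thermodynamic convex-face (exo) anomer, cis to H-5 and C18.
- The C16 methyl is endo, which is reached by delivering H to the exo face of the exocyclic enone.
- The Step 1 catalyst enantiomer is chosen to give 3.

## Route

**Step 1**
Reactants: 1 (4-methylfuran-2(5H)-one); 2 (methyl (2E)-penta-2,4-dienoate)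
Product: 3 (cis-fused 6,19-lactone/cyclohexene methyl ester; C4-Me and H-5 on the convex face, C19/C6 bridge and C20 ester on the other face)
Conditions: chiral oxazaborolidinium triflimide (20 mol%), CH2Cl2, –40 °C, 60 h (2 in excess)
Reagents that add atoms: none (both partners are numbered reactants)
Why: Proposed new method: a chiral Lewis acid binds the lactone C=O of the β-methylbutenolide and lowers its LUMO, so the 1-ester diene adds "ortho" (CH2 terminus to the β-carbon C4, ester terminus to the α-carbon C5) through an endo transition state. The catalyst pocket selects one enantioface, which sets C4 (quaternary) and C5, and the cyclic dienophile enforces the cis ring fusion; the C10 centre is erased in Step 2. The closest known reaction is chiral-Lewis-acid Diels–Alder of enones/acrylates with dienes, but β-alkyl butenolides with 1-carboxy dienes have not been used.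

**Step 2**
Reactants: 3
Product: 4 (C10-quaternary ester: C20 CO2Me, C9 CH2OBn)
Conditions: LDA (1.1 equiv), THF, –78 °C; then BOMCl, –78 → 0 °C
Reagents that add atoms: benzyl chloromethyl ether (BOMCl), ClCOCc1ccccc1
Why: Ester enolate α-alkylation (α-selective on the C1=C2 dienolate); the lactone bridge blocks the face bearing C19/C6, so the electrophile enters from the opposite face, putting C9 trans to C19 and leaving C20 cis (1,3-diaxial) to it, as in the target.

**Step 3**
Reactants: 4
Product: 5 (lactol, mixture of C6 anomers)
Conditions: DIBAL-H (1.1 equiv), CH2Cl2, –78 °C; Rochelle salt work-up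
Reagents that add atoms: none
Why: DIBAL reduction of the strained, cyclic lactone is faster than that of the hindered acyclic neopentyl methyl ester at –78 °C.

**Step 4**
Reactants: 5
Product: 6 (C6 methyl acetal, exo-OMe, cis-fused THF)
Conditions: MeOH, PPTS (10 mol%), rt, 12 h
Reagents that add atoms: methanol, CO
Why: Acid-catalysed acetalization under thermodynamic control; the convex-face methoxy anomer predominates and sets C6, and the acetal is a robust masked C6 aldehyde.

**Step 5**
Reactants: 6
Product: 7 (C20 primary alcohol, C9 OBn)
Conditions: LiAlH4, THF, 0 → 65 °C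
Reagents that add atoms: none
Why: Hydride reduction of the remaining ester; the acetal and benzyl ether are inert.

**Step 6**
Reactants: 7; 8 (methyl 3-oxopentanoate)
Product: 9 (C20 3-oxopentanoate ester)
Conditions: 8 (3 equiv), DMAP (0.2 equiv), toluene, 110 °C, MeOH distilled off
Reagents that add atoms: methyl 3-oxopentanoate, CCC(=O)CC(=O)OC
Why: β-Ketoester transesterification via an acylketene, which acylates the hindered axial neopentyl alcohol cleanly; this installs C7, C8, C15, C16 and C17.

**Step 7**
Reactants: 9
Product: 10 (ring A saturated, free C9 CH2OH)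
Conditions: H2 (1 atm), Pd(OH)2/C, EtOAc, rt
Reagents that add atoms: none
Why: Hydrogenolysis of the benzyl ether and hydrogenation of the C1=C2 alkene; the ketone, ester and acetal survive, and the product is oxidized immediately to avoid acyl migration.

**Step 8**
Reactants: 10
Product: 11 (C9 aldehyde)
Conditions: Dess–Martin periodinane, NaHCO3, CH2Cl2, 0 °C → rt
Reagents that add atoms: none
Why: Mild oxidation of the primary alcohol to a non-enolizable α-quaternary aldehyde, compatible with the β-ketoester.

**Step 9**
Reactants: 11
Product: 12 (spiro 3-propionyl-5,6-dihydropyran-2-one, C8=C9)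
Conditions: piperidine/AcOH (10 mol% each), 4 Å MS, toluene, 80 °C
Reagents that add atoms: none
Why: Intramolecular Knoevenagel condensation closes the six-membered spiro lactone (C10–C20–O–C7–C8=C9); the ring fixes the alkene geometry.

**Step 10**
Reactants: 12; 13 (1,3-butadiene)
Product: 14 (cyclohexene-fused spirolactone with C8 propionyl)
Conditions: 13 (20 equiv), BHT, toluene, 110 °C, sealed tube, 24 h
Reagents that add atoms: 1,3-butadiene, C=CC=C
Why: Diels–Alder reaction on the highly electrophilic alkylidene β-ketolactone. Suprafacial addition makes C7 and C10 cis, which fixes C8/C9 relative to each other, and butadiene adds anti to the bulky C5/C6-acetal arm and syn to C1, setting C8 and C9 relative to C10.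

**Step 11**
Reactants: 14
Product: 15 (C16 α-bromoketone, epimeric at C16)
Conditions: (i) TMSOTf, Et3N, CH2Cl2, 0 °C; (ii) NBS, THF, –78 °C
Reagents that add atoms: NBS, O=C1CCC(=O)N1Br
Why: C8 is quaternary, so enolization is only toward C16; the silyl enol ether reacts with NBS faster than the isolated cyclohexene (Rubottom-type α-bromination).

**Step 12**
Reactants: 15
Product: 16 (bicyclo[3.2.1]octan-15-one, 16-methyl, C16 epimer mixture)
Conditions: Bu3SnH (1.5 equiv, syringe pump), AIBN, benzene (0.005 M), 80 °C
Reagents that add atoms: none
Why: Radical 5-exo-trig cyclization of the α-keto radical at C16 onto C13=C12; C13 is forced by the bridged geometry, the C12 radical is reduced, and the C16 epimers converge in Steps 13–14.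

**Step 13**
Reactants: 16
Product: 17 (C15 TMS enol ether, C15=C16)
Conditions: TMSOTf, Et3N, CH2Cl2, 0 °C
Reagents that add atoms: TMSOTf, C[Si](C)(C)OS(=O)(=O)C(F)(F)F
Why: Kinetic silylation; C8 is quaternary and C13 is a bridgehead, so only the C16 enol is possible.

**Step 14**
Reactants: 17
Product: 18 (exocyclic enone, C16=C17, C15 ketone)
Conditions: Pd(OAc)2 (1.1 equiv), MeCN, rt
Reagents that add atoms: none
Why: Saegusa–Ito oxidation; β-hydride elimination can only come from the C17 methyl (the C13 bridgehead alkene is excluded by Bredt's rule), giving the α-methylene ketone regiospecifically.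

**Step 15**
Reactants: 18
Product: 19 (ludongnin I)
Conditions: H2 (1 atm), 10% Pd/C, EtOAc, rt
Reagents that add atoms: none
Why: Catalytic hydrogenation of the exocyclic enone; H is delivered to the less hindered exo face (syn to the C14 bridge), which leaves the C17 methyl endo as in the target and sets C16.

## Compound list
1 | 4-methylfuran-2(5H)-one | CC1=CC(=O)OC1 | starting material
2 | methyl (2E)-penta-2,4-dienoate | C=C/C=C/C(=O)OC | starting material
3 | methyl 3a-methyl-1-oxo-hexahydroisobenzofuran-7-carboxylate (cis-fused 6,19-lactone, C1=C2, C20 ester) | O=C1OC[C@]2(C)CC=C[C@H](C(=O)OC)[C@H]12 | intermediate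
4 | C10-BOM-alkylated lactone ester | O=C1OC[C@]2(C)CC=C[C@](COCc3ccccc3)(C(=O)OC)[C@H]12 | intermediate
5 | lactol (C6 anomer mixture) | OC1OC[C@]2(C)CC=C[C@](COCc3ccccc3)(C(=O)OC)[C@H]12 | intermediate
6 | C6 methyl acetal ester | CO[C@H]1OC[C@]2(C)CC=C[C@](COCc3ccccc3)(C(=O)OC)[C@H]12 | intermediate
7 | C20 alcohol, C9 OBn | CO[C@H]1OC[C@]2(C)CC=C[C@](COCc3ccccc3)(CO)[C@H]12 | intermediate
8 | methyl 3-oxopentanoate | CCC(=O)CC(=O)OC | starting material
9 | C20 3-oxopentanoate ester | CO[C@H]1OC[C@]2(C)CC=C[C@](COCc3ccccc3)(COC(=O)CC(=O)CC)[C@H]12 | intermediate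
10 | saturated ring A, free C9 alcohol | CO[C@H]1OC[C@]2(C)CCC[C@](CO)(COC(=O)CC(=O)CC)[C@H]12 | intermediate
11 | C9 aldehyde | CO[C@H]1OC[C@]2(C)CCC[C@](C=O)(COC(=O)CC(=O)CC)[C@H]12 | intermediate
12 | spiro 3-propionyl-dihydropyranone | CO[C@H]1OC[C@]2(C)CCC[C@]3(COC(=O)C(C(=O)CC)=C3)[C@H]12 | intermediate
13 | 1,3-butadiene | C=CC=C | starting material
14 | Diels–Alder adduct (ring C cyclohexene, C8 propionyl) | CO[C@H]1OC[C@]2(C)CCC[C@]3(COC(=O)[C@@]4(C(=O)CC)CC=CC[C@H]43)[C@H]12 | intermediate
15 | C16 α-bromoketone | CO[C@H]1OC[C@]2(C)CCC[C@]3(COC(=O)[C@@]4(C(=O)C(C)Br)CC=CC[C@H]43)[C@H]12 | intermediate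
16 | bicyclo[3.2.1] 16-methyl ketone (C16 epimers) | CO[C@H]1OC[C@]2(C)CCC[C@]3(COC(=O)[C@@]45C[C@@H](CC[C@H]43)C(C)C5=O)[C@H]12 | intermediate
17 | TMS enol ether of 16 | CO[C@H]1OC[C@]2(C)CCC[C@]3(COC(=O)[C@@]45C[C@@H](CC[C@H]43)C(C)=C5O[Si](C)(C)C)[C@H]12 | intermediate
18 | exocyclic enone | CO[C@H]1OC[C@]2(C)CCC[C@]3(COC(=O)[C@@]45C[C@@H](CC[C@H]43)C(=C)C5=O)[C@H]12 | intermediate
19 | ludongnin I | CO[C@H]1OC[C@]2(C)CCC[C@]3(COC(=O)[C@@]45C[C@@H](CC[C@H]43)[C@@H](C)C5=O)[C@H]12 | target

## Totals
Total steps: 15. Longest linear sequence: 15 (1 → 3 → 4 → … → 19). Building blocks 8 and 13 enter at Steps 6 and 10.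

**Three steps most likely to fail**
1. **Step 1 (proposed new enantioselective Diels–Alder).** The β-methylbutenolide is a poor dienophile and the ester-substituted diene is electron-poor. Fallback (known chemistry, different approach): use 8-phenylmenthyl (E)-penta-2,4-dienoate with Me2AlCl or thermal activation, separate the diastereomeric adducts by chromatography, and let the LiAlH4 reduction in Step 5 cleave the auxiliary to give 7.
2. **Step 10 (butadiene Diels–Alder).** The β-carbon C9 is neopentylic, and facial selectivity relative to C10 may be modest.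
3. **Step 12 (radical cyclization).** The 5-exo cyclization may compete with 6-endo closure to a bicyclo[2.2.2]octane. Fallback: skip the bromide and treat the enol silane of 14 with Pd(OAc)2 (Ihara–Toyota cycloalkenylation, a Pd-enolate 5-exo closure), then H2/Pd-C to give 16 and continue with Steps 13–15.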